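**Retrosynthetic overview**
1. Target 12 ⇐ 11: one final H2/Pd-C operation saturates the C4=C5 bond and removes the O-benzyl group.
2. 11 ⇐ 9 + 10: cross-metathesis of the terminal alkene with 1-tetradecene appends C6–C17.
3. 9 ⇐ 5 + 6: key C2–C3 bond by asymmetric carbonyl allylation (Brown allylboration) of the arylacetaldehyde, which sets the (R)-carbinol.
4. 5 ⇐ 4 ⇐ 3 ⇐ 2 ⇐ 1: alcohol oxidation; phenol differentiation by mono-O-demethylation then benzylation; reduction of the arylacetic acid.
5. No ring is formed in the route; the benzene ring is bought in 1.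

Assumption: the stereocentre in the given SMILES is read as (R) (O > CH2Ar > CH2-alkyl > H), so the target is (R)-1-(3-hydroxy-5-methoxyphenyl)heptadecan-2-ol.

**Route**

Step 1
Reactants: 1 (3,5-dimethoxyphenyl)acetic acid
Product: 2 2-(3,5-dimethoxyphenyl)ethan-1-ol
Conditions: LiAlH4 (1.5 equiv), THF, 0 °C → reflux, 3 h; aqueous (Fieser) work-up
Reagents that add atoms: none
Why: LiAlH4 reduction of a carboxylic acid to the primary alcohol leaves the aryl methyl ethers untouched.

Step 2
Reactants: 2 2-(3,5-dimethoxyphenyl)ethan-1-ol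
Product: 3 3-(2-hydroxyethyl)-5-methoxyphenol
Conditions: NaSEt (3.5 equiv), DMF, 150 °C, 3 h; then 1 M HCl
Reagents that add atoms: none
Why: Thiolate O-demethylation (Feutrill–Mirrington, SN2 at the methyl carbon) stops after one cleavage because the resulting electron-rich phenoxide shuts down attack on the second OMe, so the symmetric diether gives a single mono-phenol and the aliphatic OH is untouched.

Step 3
Reactants: 3 3-(2-hydroxyethyl)-5-methoxyphenol
Product: 4 2-[3-(benzyloxy)-5-methoxyphenyl]ethan-1-ol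
Conditions: BnBr (1.05 equiv), K2CO3 (1.5 equiv), acetone, reflux, 12 h
Reagents that add atoms: benzyl bromide, BrCc1ccccc1
Why: Williamson ether synthesis is chemoselective because K2CO3 deprotonates only the phenol (pKa about 10) and not the primary alcohol (pKa about 16).

Step 4
Reactants: 4 2-[3-(benzyloxy)-5-methoxyphenyl]ethan-1-ol
Product: 5 2-[3-(benzyloxy)-5-methoxyphenyl]acetaldehyde
Conditions: Dess–Martin periodinane (1.2 equiv), CH2Cl2, 0 °C → rt, 1 h; aq. Na2S2O3/NaHCO3 wash; crude 5 used at once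
Reagents that add atoms: none
Why: Dess–Martin oxidation stops at the aldehyde under near-neutral conditions that the enolisable arylacetaldehyde tolerates.

Step 5
Reactants: 5 2-[3-(benzyloxy)-5-methoxyphenyl]acetaldehyde; 6 allylmagnesium bromide
Product: 9 (R)-1-[3-(benzyloxy)-5-methoxyphenyl]pent-4-en-2-ol, via (−)-B-allyldiisopinocampheylborane 7 (not isolated), via (R)-homoallyl diisopinocampheylborinate 8 (not isolated)
Conditions: (+)-Ipc2BOMe (1.3 equiv), 6 (1.2 equiv), Et2O, −78 °C → rt, 1 h; then 5, Et2O, −78 °C, 3 h; then 3 M NaOH, 30% H2O2, rt → 40 °C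
Reagents that add atoms: (+)-B-methoxydiisopinocampheylborane [from (−)-α-pinene], COB([C@H]1C[C@H]2C[C@@H]([C@@H]1C)C2(C)C)[C@H]1C[C@H]2C[C@@H]([C@@H]1C)C2(C)C (its Ipc2B unit is present in 7 and 8 only; the three new carbons of 9 come from 6)
Why: Brown asymmetric allylboration (carbonyl allylation through a chair Zimmerman–Traxler transition state): the (−)-α-pinene-derived Ipc ligands of 7 deliver allyl to the Re face of 5, which sets the carbinol as (R) (CH2Ar outranks allyl), typically in ≥90% ee, and alkaline peroxide then cleaves borinate 8.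

Step 6
Reactants: 9 (R)-1-[3-(benzyloxy)-5-methoxyphenyl]pent-4-en-2-ol; 10 1-tetradecene
Product: 11 (2R,4E)-1-[3-(benzyloxy)-5-methoxyphenyl]heptadec-4-en-2-ol (E major; the E/Z mixture is carried on)
Conditions: Grubbs II (5 mol%), 10 (4 equiv), 1,4-benzoquinone (10 mol%), CH2Cl2, 40 °C, 12 h
Reagents that add atoms: none
Why: Olefin cross-metathesis of two terminal alkenes is driven by excess 10 and loss of ethene, tolerates the free alcohol and does not touch the carbinol centre.

Step 7
Reactants: 11 (2R,4E)-1-[3-(benzyloxy)-5-methoxyphenyl]heptadec-4-en-2-ol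
Product: 12 (R)-1-(3-hydroxy-5-methoxyphenyl)heptadecan-2-ol
Conditions: H2 (1 atm), 10% Pd/C, EtOAc/EtOH 1:1, rt, 12 h
Reagents that add atoms: none
Why: Heterogeneous catalytic hydrogenation saturates the C=C bond (either geometry) and hydrogenolyses the benzyl aryl ether in the same operation, while the homobenzylic secondary alcohol and the aryl OMe are inert, so the (R)-centre is retained.

**Compound list**
1 | (3,5-dimethoxyphenyl)acetic acid | COc1cc(CC(=O)O)cc(OC)c1 | starting material
2 | 2-(3,5-dimethoxyphenyl)ethan-1-ol | COc1cc(CCO)cc(OC)c1 | intermediate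
3 | 3-(2-hydroxyethyl)-5-methoxyphenol | COc1cc(O)cc(CCO)c1 | intermediate
4 | 2-[3-(benzyloxy)-5-methoxyphenyl]ethan-1-ol | COc1cc(CCO)cc(OCc2ccccc2)c1 | intermediate
5 | 2-[3-(benzyloxy)-5-methoxyphenyl]acetaldehyde | COc1cc(CC=O)cc(OCc2ccccc2)c1 | intermediate
6 | allylmagnesium bromide (1 M in Et2O) | C=CC[Mg]Br | starting material
7 | (−)-B-allyldiisopinocampheylborane, Ipc groups of the (−)-α-pinene series | C=CCB([C@H]1C[C@H]2C[C@@H]([C@@H]1C)C2(C)C)[C@H]1C[C@H]2C[C@@H]([C@@H]1C)C2(C)C | intermediate (not isolated)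
8 | (R)-1-[3-(benzyloxy)-5-methoxyphenyl]pent-4-en-2-yl diisopinocampheylborinate | C=CC[C@@H](OB([C@H]1C[C@H]2C[C@@H]([C@@H]1C)C2(C)C)[C@H]1C[C@H]2C[C@@H]([C@@H]1C)C2(C)C)Cc1cc(OC)cc(OCc2ccccc2)c1 | intermediate (not isolated)
9 | (R)-1-[3-(benzyloxy)-5-methoxyphenyl]pent-4-en-2-ol | C=CC[C@@H](O)Cc1cc(OC)cc(OCc2ccccc2)c1 | intermediate
10 | 1-tetradecene | C=CCCCCCCCCCCCC | starting material
11 | (2R,4E)-1-[3-(benzyloxy)-5-methoxyphenyl]heptadec-4-en-2-ol | CCCCCCCCCCCC/C=C/C[C@@H](O)Cc1cc(OC)cc(OCc2ccccc2)c1 | intermediate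
12 | (R)-1-(3-hydroxy-5-methoxyphenyl)heptadecan-2-ol | CCCCCCCCCCCCCCC[C@@H](O)Cc1cc(O)cc(OC)c1 | target

**Totals**
Total step count: 7. Longest linear sequence: 7 steps (1 → 12); 6 and 10 are bought.

**Steps most likely to fail**

Step 2 (mono-O-demethylation; risk: a mixture of unreacted 2, 3 and the fully demethylated resorcinol). The fallback sets out from 1 and comes back at 4, differentiating the two phenols by statistical alkylation instead of selective cleavage. Both methyl ethers of 1 are cleaved with 48% HBr/AcOH at reflux to (3,5-dihydroxyphenyl)acetic acid F1, which is esterified (MeOH, cat. H2SO4, reflux) to methyl (3,5-dihydroxyphenyl)acetate F2. Statistical mono-benzylation (BnBr 1.0 equiv, K2CO3, acetone; about 40%, with the dibenzyl ether removed on silica and recovered F2 recycled) gives methyl [3-(benzyloxy)-5-hydroxyphenyl]acetate F3. The remaining phenol is methylated (MeI, K2CO3, acetone) to methyl [3-(benzyloxy)-5-methoxyphenyl]acetate F4, and LiAlH4 (THF, 0 °C) reduces F4 to 4, where the route continues with step 4.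

Step 5 (risk: the enolisable aldehyde 5 self-condenses before it is trapped, or the ee stays below about 90%). The fallback sets out from 4 and comes back at 12, replacing the allylboration by a Claisen condensation followed by asymmetric hydrogenation. Alcohol 4 is oxidised with TEMPO (cat.)/PhI(OAc)2 in MeCN/H2O to [3-(benzyloxy)-5-methoxyphenyl]acetic acid F5. CDI in THF converts it into the acyl imidazolide 2-[3-(benzyloxy)-5-methoxyphenyl]-1-(imidazol-1-yl)ethan-1-one F6 (used in the flask), which undergoes crossed Claisen condensation with the lithium enolate of ethyl acetate (LDA, EtOAc, 3 equiv, THF, −78 °C) to ethyl 4-[3-(benzyloxy)-5-methoxyphenyl]-3-oxobutanoate F7. Noyori hydrogenation (RuCl2[(S)-BINAP] cat., H2 50 atm, EtOH, 50 °C) gives ethyl (S)-4-[3-(benzyloxy)-5-methoxyphenyl]-3-hydroxybutanoate F8; the (S) descriptor here is the same spatial arrangement as (R) in 9 and 12, because CH2CO2Et outranks CH2Ar. TBSCl/imidazole/DMF gives ethyl (S)-4-[3-(benzyloxy)-5-methoxyphenyl]-3-[(tert-butyldimethylsilyl)oxy]butanoate F9, and DIBAL-H (CH2Cl2, −78 °C) gives (S)-4-[3-(benzyloxy)-5-methoxyphenyl]-3-[(tert-butyldimethylsilyl)oxy]butanal F10. Wittig olefination with the ylide from tridecyltriphenylphosphonium bromide and NaHMDS (THF, −78 °C → rt) gives the (Z)-alkene tert-butyl({(2R,4Z)-1-[3-(benzyloxy)-5-methoxyphenyl]heptadec-4-en-2-yl}oxy)dimethylsilane F11. TBAF in THF gives (2R,4Z)-1-[3-(benzyloxy)-5-methoxyphenyl]heptadec-4-en-2-ol F12, the Z isomer of 11, which under the conditions of step 7 gives 12.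

Step 6 (risk: homodimers and, worse, Ru-hydride double-bond migration that gives chain-shortened homologues which cannot be separated after step 7). The fallback sets out from 9 and comes back at 12, building the chain by olefination with a reagent of defined length instead of metathesis. Alcohol 9 is silylated (TBSCl, imidazole, DMF) to tert-butyl({(R)-1-[3-(benzyloxy)-5-methoxyphenyl]pent-4-en-2-yl}oxy)dimethylsilane F13. The terminal alkene is cleaved (OsO4 cat., NaIO4, 2,6-lutidine, dioxane/H2O) to (S)-4-[3-(benzyloxy)-5-methoxyphenyl]-3-[(tert-butyldimethylsilyl)oxy]butanal F10, the same aldehyde as in the fallback for step 5 (descriptor changed by CIP ranking only). From there the sequence described above is used: Wittig reaction with the C13 ylide to the (Z)-alkene silyl ether F11, TBAF to the (Z)-alkenol F12, and hydrogenation/hydrogenolysis as in step 7 to 12.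

**Further compounds**
F1 | step 2 | (3,5-dihydroxyphenyl)acetic acid | OC(=O)Cc1cc(O)cc(O)c1
F2 | step 2 | methyl (3,5-dihydroxyphenyl)acetate | COC(=O)Cc1cc(O)cc(O)c1
F3 | step 2 | methyl [3-(benzyloxy)-5-hydroxyphenyl]acetate | COC(=O)Cc1cc(O)cc(OCc2ccccc2)c1
F4 | step 2 | methyl [3-(benzyloxy)-5-methoxyphenyl]acetate | COC(=O)Cc1cc(OC)cc(OCc2ccccc2)c1
F5 | step 5 | [3-(benzyloxy)-5-methoxyphenyl]acetic acid | COc1cc(CC(=O)O)cc(OCc2ccccc2)c1
F6 | step 5 | 2-[3-(benzyloxy)-5-methoxyphenyl]-1-(imidazol-1-yl)ethan-1-one | COc1cc(CC(=O)n2ccnc2)cc(OCc2ccccc2)c1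
F7 | step 5 | ethyl 4-[3-(benzyloxy)-5-methoxyphenyl]-3-oxobutanoate | CCOC(=O)CC(=O)Cc1cc(OC)cc(OCc2ccccc2)c1
F8 | step 5 | ethyl (S)-4-[3-(benzyloxy)-5-methoxyphenyl]-3-hydroxybutanoate | CCOC(=O)C[C@@H](O)Cc1cc(OC)cc(OCc2ccccc2)c1
F9 | step 5 | ethyl (S)-4-[3-(benzyloxy)-5-methoxyphenyl]-3-[(tert-butyldimethylsilyl)oxy]butanoate | CCOC(=O)C[C@@H](O[Si](C)(C)C(C)(C)C)Cc1cc(OC)cc(OCc2ccccc2)c1
F10 | step 5 | (S)-4-[3-(benzyloxy)-5-methoxyphenyl]-3-[(tert-butyldimethylsilyl)oxy]butanal | O=CC[C@@H](O[Si](C)(C)C(C)(C)C)Cc1cc(OC)cc(OCc2ccccc2)c1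
F11 | step 5 | tert-butyl({(2R,4Z)-1-[3-(benzyloxy)-5-methoxyphenyl]heptadec-4-en-2-yl}oxy)dimethylsilane | CCCCCCCCCCCC/C=C\C[C@@H](O[Si](C)(C)C(C)(C)C)Cc1cc(OC)cc(OCc2ccccc2)c1
F12 | step 5 | (2R,4Z)-1-[3-(benzyloxy)-5-methoxyphenyl]heptadec-4-en-2-ol | CCCCCCCCCCCC/C=C\C[C@@H](O)Cc1cc(OC)cc(OCc2ccccc2)c1
F13 | step 6 | tert-butyl({(R)-1-[3-(benzyloxy)-5-methoxyphenyl]pent-4-en-2-yl}oxy)dimethylsilane | C=CC[C@@H](O[Si](C)(C)C(C)(C)C)Cc1cc(OC)cc(OCc2ccccc2)c1
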